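**Retrosynthetic overview**

1. Target ⇒ (hydrogenolysis of three O-benzyl groups) the fully protected diacetate. Its C2'–OAc / CO2Bn pair is the opened and capped form of a (3R)-3-alkyl-6,8-bis(benzyloxy)-3,4-dihydroisocoumarin.
2. Dihydroisocoumarin ⇒ Ar–C1' disconnection: carboxylate-directed ortho-C–H alkylation/lactonisation of 2,4-bis(benzyloxy)benzoic acid (from 2,4-dihydroxybenzoic acid) with a (12'S)-hydroxy-(2'R)-epoxide.
3. Key step: hydroxy-epoxide ⇒ 1,7-dibromoheptane. The symmetric C7 di-Grignard reagent is desymmetrised in one flask: one C–Mg end opens (S)-propylene oxide (C10'–C11' bond, sets C12'), the other opens (R)-epichlorohydrin (C3'–C4' bond, sets C2').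
4. Rings: the benzene ring is bought. The oxirane is made in step 2, the δ-lactone in step 3 (consuming the oxirane), and the lactone is opened again in step 4, so only the arene remains.

Assumption: (S)-propylene oxide and (R)-epichlorohydrin (each ≥99% ee) are bought; side-chain carbons are numbered C1' (benzylic) to C13'.

**Route**

Step 1
Reactants: 1 2,4-dihydroxybenzoic acid
Product: 3 2,4-bis(benzyloxy)benzoic acid, via benzyl ester 2 (not isolated)
Conditions: BnBr (3.5 equiv), K2CO3 (4 equiv), DMF, 70 °C; then KOH, MeOH/H2O, reflux; HCl work-up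
Reagents that add atoms: benzyl bromide BrCc1ccccc1; potassium hydroxide [K+].[OH-]
Why: Williamson O-benzylation (SN2) of the carboxylate and both phenols, the chelated 2-OH included at 70 °C, followed by saponification of the benzyl ester alone, returns the free acid that step 3 needs as directing group; no stereocentre is involved.

Step 2
Reactants: 4 1,7-dibromoheptane; 5 (S)-propylene oxide; 6 (R)-epichlorohydrin
Product: 10 (2S)-11-[(2R)-oxiran-2-yl]undecan-2-ol, via di-Grignard reagent 7 (not isolated), via alkoxide Grignard reagent 8 (not isolated), via chlorohydrin 9 (not isolated)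
Conditions: Mg (2.5 equiv), THF, 40 °C; CuI (10 mol %), then 5 (1.0 equiv), −30 °C; then 6 (1.3 equiv), −40 to 0 °C; then NaOH (5 M aq), rt
Reagents that add atoms: none
Why: This is the key step: CuI-catalysed SN2 opening of a terminal epoxide by a Grignard reagent occurs only at the CH2 carbon, so the two equivalent C–Mg ends of symmetric 7 are differentiated statistically (at most about half of the material becomes the mixed product; the non-polar bis-epoxide and the polar diol side products are removed by chromatography), the carbinol centre (S) comes unchanged from 5, and the oxirane centre (R) comes unchanged from 6 because neither the opening nor the Williamson-type chlorohydrin-to-oxirane closure touches the C–O stereocentre.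

Step 3
Reactants: 3 2,4-bis(benzyloxy)benzoic acid; 10 (2S)-11-[(2R)-oxiran-2-yl]undecan-2-ol
Product: 12 (3R)-6,8-bis(benzyloxy)-3-[(10S)-10-hydroxyundecyl]-3,4-dihydro-1H-isochromen-1-one, via hydroxy acid 11 (not isolated)
Conditions: Pd(OAc)2 (5 mol %), N-acetyl-L-tert-leucine (10 mol %), KOAc (1.0 equiv), HFIP, 60 °C; 10 used in 1.5 equiv
Reagents that add atoms: none
Why: Known carboxylate-directed ortho-C–H alkylation of benzoic acids by terminal epoxides under Pd(OAc)2/mono-protected amino acid catalysis: C–H palladation at C6 (the only free ortho position), SN2 attack of the aryl–palladium bond on the oxirane CH2, and lactonisation of hydroxy acid 11 in HFIP give the 3,4-dihydroisocoumarin, the untouched C–O stereocentre becoming C3 (R).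

Step 4
Reactants: 12 (3R)-6,8-bis(benzyloxy)-3-[(10S)-10-hydroxyundecyl]-3,4-dihydro-1H-isochromen-1-one
Product: 15 benzyl 2,4-bis(benzyloxy)-6-[(2R,12S)-2,12-diacetoxytridecyl]benzoate, via potassium carboxylate 13 (not isolated), via hydroxy benzyl ester 14 (not isolated)
Conditions: KOH (1.05 equiv), THF/H2O, 40 °C; evaporate, PhMe azeotrope; BnBr (1.3 equiv), DMF, rt; then Ac2O (6 equiv), pyridine, DMAP (0.1 equiv), 0 °C to rt
Reagents that add atoms: potassium hydroxide [K+].[OH-]; benzyl bromide BrCc1ccccc1; acetic anhydride CC(=O)OC(C)=O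
Why: Lactone saponification, SN2 benzylation of the carboxylate and DMAP-catalysed acetylation are run in one flask because the hindered 2,6-disubstituted benzyl ester 14 cannot be activated by Ac2O towards relactonisation (a free carboxylate could, through a mixed anhydride) and is acetylated before base-induced lactonisation sets in; both C–O stereocentres are retained.

Step 5
Reactants: 15 benzyl 2,4-bis(benzyloxy)-6-[(2R,12S)-2,12-diacetoxytridecyl]benzoate
Product: 16 2-[(2R,12S)-2,12-diacetoxytridecyl]-4,6-dihydroxybenzoic acid (CNP0203944.1)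
Conditions: H2 (1 atm), Pd/C (10 wt %), EtOAc, rt
Reagents that add atoms: none
Why: Hydrogenolysis over Pd/C cleaves the two benzyl ethers and the benzyl ester as toluene, whereas the secondary acetates (one homobenzylic, none benzylic), the arene and both stereocentres are inert, and the acetylated C2' oxygen can no longer lactonise onto the liberated acid.

**Compound list**

1 | 2,4-dihydroxybenzoic acid | OC(=O)c1ccc(O)cc1O | starting material
2 | benzyl 2,4-bis(benzyloxy)benzoate | O=C(OCc1ccccc1)c1ccc(OCc2ccccc2)cc1OCc1ccccc1 | intermediate (not isolated)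
3 | 2,4-bis(benzyloxy)benzoic acid | OC(=O)c1ccc(OCc2ccccc2)cc1OCc1ccccc1 | intermediate
4 | 1,7-dibromoheptane | BrCCCCCCCBr | starting material
5 | (S)-propylene oxide [(2S)-2-methyloxirane] | C[C@H]1CO1 | starting material
6 | (R)-epichlorohydrin [(2R)-2-(chloromethyl)oxirane] | ClC[C@H]1CO1 | starting material
7 | heptane-1,7-diylbis(magnesium bromide) | Br[Mg]CCCCCCC[Mg]Br | intermediate (not isolated)
8 | bromomagnesium (2S)-10-(bromomagnesio)decan-2-olate | C[C@H](O[Mg]Br)CCCCCCCC[Mg]Br | intermediate (not isolated)
9 | (2R,12S)-1-chlorotridecane-2,12-diol (present as its bis(bromomagnesium) alkoxide) | C[C@H](O)CCCCCCCCC[C@@H](O)CCl | intermediate (not isolated)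
10 | (2S)-11-[(2R)-oxiran-2-yl]undecan-2-ol | C[C@H](O)CCCCCCCCC[C@@H]1CO1 | intermediate
11 | 2,4-bis(benzyloxy)-6-[(2R,12S)-2,12-dihydroxytridecyl]benzoic acid | C[C@H](O)CCCCCCCCC[C@@H](O)Cc1cc(OCc2ccccc2)cc(OCc2ccccc2)c1C(=O)O | intermediate (not isolated)
12 | (3R)-6,8-bis(benzyloxy)-3-[(10S)-10-hydroxyundecyl]-3,4-dihydro-1H-isochromen-1-one | C[C@H](O)CCCCCCCCC[C@@H]1Cc2cc(OCc3ccccc3)cc(OCc3ccccc3)c2C(=O)O1 | intermediate
13 | potassium 2,4-bis(benzyloxy)-6-[(2R,12S)-2,12-dihydroxytridecyl]benzoate | C[C@H](O)CCCCCCCCC[C@@H](O)Cc1cc(OCc2ccccc2)cc(OCc2ccccc2)c1C(=O)[O-].[K+] | intermediate (not isolated)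
14 | benzyl 2,4-bis(benzyloxy)-6-[(2R,12S)-2,12-dihydroxytridecyl]benzoate | C[C@H](O)CCCCCCCCC[C@@H](O)Cc1cc(OCc2ccccc2)cc(OCc2ccccc2)c1C(=O)OCc1ccccc1 | intermediate (not isolated)
15 | benzyl 2,4-bis(benzyloxy)-6-[(2R,12S)-2,12-diacetoxytridecyl]benzoate | CC(=O)O[C@H](CCCCCCCCC[C@H](C)OC(C)=O)Cc1cc(OCc2ccccc2)cc(OCc2ccccc2)c1C(=O)OCc1ccccc1 | intermediate
16 | 2-[(2R,12S)-2,12-diacetoxytridecyl]-4,6-dihydroxybenzoic acid (CNP0203944.1) | CC(=O)O[C@H](CCCCCCCCC[C@H](C)OC(C)=O)Cc1cc(O)cc(O)c1C(=O)O | target

**Totals**

Total step count: 5.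
Longest linear sequence: 4 steps (4 → 10 → 12 → 15 → 16; the arene branch 1 → 3 → 12 → 15 → 16 is equally long).

**Three steps most likely to fail, with fallbacks**

1. The desymmetrising double opening (step 2). The two ends of 7 react independently, so the mixed product is capped near 50 %, and di-Grignard formation itself loses material to Wurtz coupling. The fallback sets out from 7 and 6 and comes back to the route at 10. Treat 7 with 6 alone (2.4 equiv, CuI 10 mol %, THF, −40 °C) to give (2R,12R)-1,13-dichlorotridecane-2,12-diol F1 as its magnesium alkoxide, which is not isolated. Close both chlorohydrins with aqueous NaOH to the C2-symmetric bis-epoxide (2R,2'R)-2,2'-(nonane-1,9-diyl)bis(oxirane) F2, which is purified. The symmetry is then broken by hydride instead of by a second carbon electrophile: LiBHEt3 (1.0 equiv, THF, −78 to 0 °C) opens one of the two homotopic oxiranes at CH2 and gives 10 (the (R)-oxirane becomes the (S)-carbinol only because the CIP ranking changes). Recovered F2 is recycled, and the bis-epoxide side product of step 2 itself can be fed into the same hydride opening.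

2. The C–H alkylation/lactonisation (step 3). The electron-rich, ortho-alkoxy acid may palladate slowly, and the epoxide may be consumed by HFIP or acetate before it is attacked. The fallback sets out from 10 and comes back to the route at 12; it builds the aryl–carbon bond with a stoichiometric aryl nucleophile and adds the carbonyl afterwards. Bought 1-bromo-3,5-bis(benzyloxy)benzene F3 is converted with Mg in THF into [3,5-bis(benzyloxy)phenyl]magnesium bromide F4. F4 (2.2 equiv, the excess serving as base for the free hydroxyl) with CuI (10 mol %) in THF at −30 to 0 °C opens 10 at the oxirane CH2 and gives (2R,12S)-1-[3,5-bis(benzyloxy)phenyl]tridecane-2,12-diol F5. NBS (1.0 equiv, MeCN, 0 °C) brominates the ring ortho to the chain and para to a benzyloxy group and gives (2R,12S)-1-[2-bromo-3,5-bis(benzyloxy)phenyl]tridecane-2,12-diol F6. Intramolecular alkoxycarbonylation of F6 (Pd(OAc)2 5 mol %, Xantphos, CO 1 atm, K2CO3, toluene, 100 °C) closes the six-membered lactone through the C2 hydroxyl and delivers 12.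

3. The one-flask opening, benzylation and acetylation (step 4). Hydroxy ester 14 may relactonise to 12 before it is acetylated. The fallback sets out from 12 and comes back to the route at 16; it leaves the carboxylate unprotected and relies on the far higher nucleophilicity of alkoxides. 12 is opened with KOH as in step 4 to 13 and dried. The two hydroxyls are deprotonated with NaH (2.5 equiv, THF, 0 °C), and the cold solution is added to excess Ac2O in THF at −78 °C, so that both alkoxides are acetylated before the hindered carboxylate can form a mixed anhydride. Aqueous work-up at pH 3 (HCl) gives 2,4-bis(benzyloxy)-6-[(2R,12S)-2,12-diacetoxytridecyl]benzoic acid F7, which can no longer lactonise. Hydrogenolysis of F7 (H2, Pd/C, EtOAc, rt) removes the two benzyl ethers and gives 16.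

**Further compounds**

F1 | step 2 | (2R,12R)-1,13-dichlorotridecane-2,12-diol | ClC[C@H](O)CCCCCCCCC[C@@H](O)CCl
F2 | step 2 | (2R,2'R)-2,2'-(nonane-1,9-diyl)bis(oxirane) | C1O[C@@H]1CCCCCCCCC[C@@H]1CO1
F3 | step 3 | 1-bromo-3,5-bis(benzyloxy)benzene | Brc1cc(OCc2ccccc2)cc(OCc2ccccc2)c1
F4 | step 3 | [3,5-bis(benzyloxy)phenyl]magnesium bromide | Br[Mg]c1cc(OCc2ccccc2)cc(OCc2ccccc2)c1
F5 | step 3 | (2R,12S)-1-[3,5-bis(benzyloxy)phenyl]tridecane-2,12-diol | C[C@H](O)CCCCCCCCC[C@@H](O)Cc1cc(OCc2ccccc2)cc(OCc2ccccc2)c1
F6 | step 3 | (2R,12S)-1-[2-bromo-3,5-bis(benzyloxy)phenyl]tridecane-2,12-diol | C[C@H](O)CCCCCCCCC[C@@H](O)Cc1cc(OCc2ccccc2)cc(OCc2ccccc2)c1Br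
F7 | step 4 | 2,4-bis(benzyloxy)-6-[(2R,12S)-2,12-diacetoxytridecyl]benzoic acid | CC(=O)O[C@H](CCCCCCCCC[C@H](C)OC(C)=O)Cc1cc(OCc2ccccc2)cc(OCc2ccccc2)c1C(=O)O
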